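**Plan**

- Retrosynthesis: the quinone ring is cut at two opposite acyl–alkenyl bonds, C(=O)–C(furyl) and, across the ring, CH–C(=O). This gives an (E)-3-(furan-2-yl)acryloyl imide and cyclopropenone. Further cuts: furan C2–vinyl bond, furan C5–B bond, the prenyl C=C, the ester C–O bond and the carbinol–allyl C–C bond.
- Enabling feature: the quinone ring is a head-to-tail union of two O=C–C=C units. Its furyl-bearing carbon is the β-carbon of an acryloyl unit with a vinylic C–H cis to that carbonyl. The other three ring carbons, C(=O)–CH=CH, are a cyclopropenone opened at one acyl–vinyl bond; this three-membered ring is absent from the target and supplies the strain.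
- Forward order: the furan ring is bought as furan-3-carbaldehyde. The side chain is built by allylation, acylation and cross-metathesis. C5 borylation and a boron-Heck reaction attach the acryloyl imide. The quinone ring is closed last by a rhodium-catalysed [3+3] annulation with cyclopropenone, itself made in three steps.
- Stereochemistry: the single (R) centre is set in step 1 by reagent-controlled Brown allylboration and carried through as its ester.

Key step: step 9

Remark: the target stereocentre is (R) by the CIP rules (O > furan-3-yl > CH2 > H); the quinone is made in the last step so that no later reagent has to tolerate it.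

**Route**

Step 1
Reactants: 1 furan-3-carbaldehyde
Product: 3 (1R)-1-(furan-3-yl)but-3-en-1-ol, via borinate ester 2 (not isolated)
Conditions: (+)-Ipc2B(allyl) (derived from (−)-α-pinene, 1 M in pentane, 1.2 equiv), Et2O, −78 °C; then NaOH, 30% H2O2, 0 °C to 25 °C
Reagents that add atoms: (+)-B-allyldiisopinocampheylborane, C=CCB([C@H]1C[C@H]2C[C@@H]([C@@H]1C)C2(C)C)[C@H]1C[C@H]2C[C@@H]([C@@H]1C)C2(C)C
Why: Brown asymmetric allylboration, in which the (−)-α-pinene-derived reagent should deliver allyl to the Re face of the aldehyde through a chair-like six-membered transition state and so set the (R) carbinol, after which alkaline peroxide cleaves borinate 2.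

Step 2
Reactants: 3 (1R)-1-(furan-3-yl)but-3-en-1-ol
Product: 4 (1R)-1-(furan-3-yl)but-3-en-1-yl 3-methylbutanoate
Conditions: 3-methylbutanoyl chloride (1.2 equiv), Et3N (1.5 equiv), DMAP (5 mol%), CH2Cl2, 0 °C to 25 °C
Reagents that add atoms: 3-methylbutanoyl chloride, CC(C)CC(=O)Cl
Why: DMAP-catalysed O-acylation (nucleophilic acyl substitution) takes place at oxygen only, so the C–O bond of the stereocentre is untouched and the configuration is retained.

Step 3
Reactants: 4 (1R)-1-(furan-3-yl)but-3-en-1-yl 3-methylbutanoate
Product: 5 (1R)-1-(furan-3-yl)-4-methylpent-3-en-1-yl 3-methylbutanoate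
Conditions: 2-methylbut-2-ene (large excess), second-generation Grubbs catalyst RuCl2(=CHPh)(PCy3)(H2IMes) (5 mol%), CH2Cl2, 40 °C
Reagents that add atoms: 2-methylbut-2-ene, CC=C(C)C
Why: Olefin cross-metathesis exchanges the terminal methylene for the isopropylidene of 2-methylbut-2-ene, while furan, ester and stereocentre are inert to the ruthenium carbene.

Step 4
Reactants: 5 (1R)-1-(furan-3-yl)-4-methylpent-3-en-1-yl 3-methylbutanoate
Product: 6 (1R)-4-methyl-1-[5-(4,4,5,5-tetramethyl-1,3,2-dioxaborolan-2-yl)furan-3-yl]pent-3-en-1-yl 3-methylbutanoate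
Conditions: B2pin2 (1.0 equiv), [Ir(OMe)(cod)]2 (1.5 mol%), 4,4′-di-tert-butyl-2,2′-bipyridine (3 mol%), hexane, 25 °C
Reagents that add atoms: bis(pinacolato)diboron, CC1(C)OB(OC1(C)C)B1OC(C)(C)C(C)(C)O1
Why: Iridium-catalysed aromatic C–H borylation is governed by sterics, so the α C–H at C5, remote from the branched C3 substituent, should react in preference to C2–H and the β C–H.

Step 5
Reactants: 6 (1R)-4-methyl-1-[5-(4,4,5,5-tetramethyl-1,3,2-dioxaborolan-2-yl)furan-3-yl]pent-3-en-1-yl 3-methylbutanoate; 7 3-(prop-2-enoyl)-1,3-oxazolidin-2-one
Product: 8 (1R)-4-methyl-1-{5-[(1E)-3-oxo-3-(2-oxo-1,3-oxazolidin-3-yl)prop-1-en-1-yl]furan-3-yl}pent-3-en-1-yl 3-methylbutanoate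
Conditions: 7 (1.5 equiv), Pd(OAc)2 (5 mol%), 2,9-dimethyl-1,10-phenanthroline (6 mol%), O2 (1 atm), N,N-dimethylacetamide, 40 °C
Reagents that add atoms: none
Why: Oxidative (boron) Heck reaction, in which transmetalation of 6 to divalent palladium, syn insertion of the acryloyl alkene and β-hydride elimination should give the (E)-enoyl imide while O2 reoxidises zerovalent palladium, so no base is present that could promote protodeboronation.

Step 6
Reactants: 9 2,3-dichloroprop-1-ene
Product: 11 1-bromo-3-chloro-2,2-dimethoxypropane, via chloro ether 10 (not isolated)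
Conditions: N-bromosuccinimide (1.0 equiv), MeOH, H2SO4 (cat.), 25 °C
Reagents that add atoms: N-bromosuccinimide, O=C1CCC(=O)N1Br; methanol, CO
Why: Bromomethoxylation, in which methanol opens the bromonium ion at the chlorine-bearing carbon (Markovnikov) to give 10, whose geminal chloride is then replaced by methanol through an oxocarbenium ion to give the ketal.

Step 7
Reactants: 11 1-bromo-3-chloro-2,2-dimethoxypropane
Product: 13 3,3-dimethoxycyclopropene, via chlorocyclopropane 12 (not isolated)
Conditions: KNH2 (3 equiv), liquid NH3, Et2O, −50 °C; then NH4Cl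
Reagents that add atoms: none
Why: Double dehydrohalogenation, in which amide deprotonates the chloromethyl group, 3-exo-tet displacement of bromide gives 12, and 1,2-elimination of HCl then gives the cyclopropene, held as its potassium salt until the NH4Cl quench.

Step 8
Reactants: 13 3,3-dimethoxycyclopropene
Product: 14 cycloprop-2-en-1-one
Conditions: H2O, H2SO4 (cat.), CH2Cl2, 0 °C; dried over Na2SO4 and kept cold as a titrated solution
Reagents that add atoms: water, O
Why: Acid-catalysed ketal hydrolysis, whose product ketone is stabilised by its hydroxycyclopropenylium (aromatic two-π-electron) character and should therefore survive cold dilute acid.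

Step 9
Reactants: 8 (1R)-4-methyl-1-{5-[(1E)-3-oxo-3-(2-oxo-1,3-oxazolidin-3-yl)prop-1-en-1-yl]furan-3-yl}pent-3-en-1-yl 3-methylbutanoate; 14 cycloprop-2-en-1-one
Product: 15 (1R)-1-[5-(3,6-dioxocyclohexa-1,4-dien-1-yl)furan-3-yl]-4-methylpent-3-en-1-yl 3-methylbutanoate
Conditions: [Cp*Rh(MeCN)3](SbF6)2 (5 mol%), NaOPiv (20 mol%), 14 (3 equiv, added over 6 h), ClCH2CH2Cl, 40 °C
Reagents that add atoms: none
Why: Proposed new method: pivalate-assisted cleavage of the vinylic C–H cis to the imide carbonyl of 8 should give a five-membered O-bound alkenyl–rhodium (trivalent rhodium throughout), which adds across the C=O of 14; strain-driven β-carbon elimination then opens the cyclopropenoxide to a (Z)-β-acylvinyl–rhodium, and this adds to the imide carbonyl and expels oxazolidinone, so that the C(=O)–C(furyl) bond and the opposite CH–C(=O) bond of the quinone are both made in one redox-neutral catalytic cycle. The closest known reaction types are the trivalent-rhodium C–H acylation of arenes with cyclopropenones (same carbonyl insertion and ring opening, ended by protonation) and the rhodium-catalysed indenone annulation of aryl imides with alkynes (alkenyl–rhodium addition to the directing imide with C–N cleavage); their union in a [3+3] sense on an acryloyl imide has not been shown. The quinone ring closes by 6-exo-trig attack of the alkenyl–rhodium carbon on the imide carbonyl, and the cleaved three-membered ring is the temporary element. No stereocentre is formed, and the existing one is remote from the reacting atoms. The step needs site selectivity for the vinylic C–H over the furan C–H bonds, which the (E)-geometry and the five-membered chelate should secure, and cross-selectivity, which follows because only 8 has a directing group and only 14 a strained ketone. It also needs ring closure to outrun protodemetalation, which the cis placement of rhodium and imide after ring opening and the low acid concentration should favour.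

**Compound list**

1 | furan-3-carbaldehyde | O=Cc1ccoc1 | starting material
2 | (1R)-1-(furan-3-yl)but-3-en-1-yl diisopinocampheylborinate | C=CC[C@@H](OB([C@H]1C[C@H]2C[C@@H]([C@@H]1C)C2(C)C)[C@H]1C[C@H]2C[C@@H]([C@@H]1C)C2(C)C)c1ccoc1 | intermediate
3 | (1R)-1-(furan-3-yl)but-3-en-1-ol | C=CC[C@@H](O)c1ccoc1 | intermediate
4 | (1R)-1-(furan-3-yl)but-3-en-1-yl 3-methylbutanoate | C=CC[C@@H](OC(=O)CC(C)C)c1ccoc1 | intermediate
5 | (1R)-1-(furan-3-yl)-4-methylpent-3-en-1-yl 3-methylbutanoate | CC(C)=CC[C@@H](OC(=O)CC(C)C)c1ccoc1 | intermediate
6 | (1R)-4-methyl-1-[5-(4,4,5,5-tetramethyl-1,3,2-dioxaborolan-2-yl)furan-3-yl]pent-3-en-1-yl 3-methylbutanoate | CC(C)=CC[C@@H](OC(=O)CC(C)C)c1coc(B2OC(C)(C)C(C)(C)O2)c1 | intermediate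
7 | 3-(prop-2-enoyl)-1,3-oxazolidin-2-one | C=CC(=O)N1CCOC1=O | starting material
8 | (1R)-4-methyl-1-{5-[(1E)-3-oxo-3-(2-oxo-1,3-oxazolidin-3-yl)prop-1-en-1-yl]furan-3-yl}pent-3-en-1-yl 3-methylbutanoate | CC(C)=CC[C@@H](OC(=O)CC(C)C)c1coc(/C=C/C(=O)N2CCOC2=O)c1 | intermediate
9 | 2,3-dichloroprop-1-ene | C=C(Cl)CCl | starting material
10 | 1-bromo-2,3-dichloro-2-methoxypropane (racemic) | COC(Cl)(CBr)CCl | intermediate
11 | 1-bromo-3-chloro-2,2-dimethoxypropane | COC(CBr)(CCl)OC | intermediate
12 | 2-chloro-1,1-dimethoxycyclopropane (racemic) | COC1(OC)CC1Cl | intermediate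
13 | 3,3-dimethoxycyclopropene | COC1(OC)C=C1 | intermediate
14 | cycloprop-2-en-1-one | O=C1C=C1 | intermediate
15 | (1R)-1-[5-(3,6-dioxocyclohexa-1,4-dien-1-yl)furan-3-yl]-4-methylpent-3-en-1-yl 3-methylbutanoate | CC(C)=CC[C@@H](OC(=O)CC(C)C)c1coc(C2=CC(=O)C=CC2=O)c1 | target

**Step count and risks**

Total step count: 9. Longest linear sequence: 6 (steps 1, 2, 3, 4, 5 and 9); steps 6 to 8 form the convergent branch to 14.

Steps most likely to fail:

1. Step 9 (proposed new method). The alkenyl–rhodium formed by ring opening may be protonated before it closes the ring, which would stop at open-chain C–H acylation. Cyclopropenone may be lost to polymerisation. The cationic metal may ionise the furylcarbinyl ester, with erosion of configuration, or be held back by the quinone as it forms. Fallback by known chemistry, setting out from 6 and coming back at 15: Suzuki–Miyaura coupling of 6 with 2-bromo-1,4-dimethoxybenzene (COc1ccc(OC)c(Br)c1; PdCl2(dppf), K3PO4, 1,4-dioxane/H2O, 60 °C) should give (1R)-1-[5-(2,5-dimethoxyphenyl)furan-3-yl]-4-methylpent-3-en-1-yl 3-methylbutanoate F1. Oxidative demethylation of F1 with (NH4)2Ce(NO3)6 in MeCN/H2O at 0 °C should then give 15. In this fallback the six-membered ring is bought as an arene and not built.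

2. Step 5. Protodeboronation of the 2-furyl boronate or its oxidative homocoupling may outrun transmetalation and insertion. Fallback, setting out from 6 and coming back at 8: CuBr2 in MeOH/H2O at 60 °C should turn the C–B bond into a C–Br bond and give (1R)-1-(5-bromofuran-3-yl)-4-methylpent-3-en-1-yl 3-methylbutanoate F2. A Mizoroki–Heck reaction of F2 with 7 (Pd(OAc)2, P(o-tol)3, Et3N, MeCN, 80 °C) should then give 8. The furan enters as the electrophile, so no boron species has to survive the coupling.

3. Step 4. Site selectivity between the two α C–H bonds (C5 against C2) may be lost, or the pinacolborane released may hydroborate the prenyl alkene. Fallback, setting out from 5 and coming back at 8: a dehydrogenative (Fujiwara–Moritani) Heck reaction of 5 with 7 (Pd(OAc)2 10 mol%, Cu(OAc)2, O2, AcOH/1,4-dioxane, 60 °C). Electrophilic palladation of the more accessible α-carbon C5 is followed by insertion of 7 and β-hydride elimination; the C2 isomer, if formed, would be removed by chromatography. This bypasses 6 and all boron chemistry and makes no new compound (F0).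

**Further compounds**

F1 | step 9 | (1R)-1-[5-(2,5-dimethoxyphenyl)furan-3-yl]-4-methylpent-3-en-1-yl 3-methylbutanoate | CC(C)=CC[C@@H](OC(=O)CC(C)C)c1coc(-c2cc(OC)ccc2OC)c1
F2 | step 5 | (1R)-1-(5-bromofuran-3-yl)-4-methylpent-3-en-1-yl 3-methylbutanoate | CC(C)=CC[C@@H](OC(=O)CC(C)C)c1coc(Br)c1
F0 | step 4 | none | none
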